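The constants of the single steps are unknown to me, but one ratio of them is enough for the end of this flask. If I divide the rate at which target forms by the rate at which other capture product forms, the intermediate and time drop out, leaving the rate constant of first nucleophile over that of second nucleophile, times the ratio of the two concentrations. Integrated, this says that the fraction of first nucleophile left equals the fraction of second nucleophile left raised to the power S, where S is that ratio of the two constants.

| setting | violet | amber | green | flask |
|---|---|---|---|---|
| solid substrate | 0.67 M | 1.5 M | 1 M | 1.0 M |
| first nucleophile | 0.70 M | 0.70 M | 0.70 M | 0.700 M |
| second nucleophile | 1.2 M | 1.2 M | 2.4 M | 1.20 M |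
| remark | run made earlier | run made earlier | run made earlier |  |
| time |  |  |  | 2.5 h |

| run | time / min | other capture product / % | target / % |
|---|---|---|---|
| violet | 25.0 | 32.1 | 67.7 |
| violet | 50.0 | 33.1 | 65.9 |
| violet | 80.0 | 33.8 | 67.5 |
| violet | 90.0 | 33.1 | 67.1 |
| violet | 120 | 33.3 | 66.6 |
| amber | 25.0 | 52.4 | 46.6 |
| amber | 50.0 | 54.1 | 46.9 |
| amber | 80.0 | 52.9 | 45.6 |
| amber | 90.0 | 53.7 | 45.6 |
| amber | 120 | 54.2 | 46.4 |
| green | 10.0 | 32.1 | 35.0 |
| green | 30.0 | 50.1 | 48.3 |
| green | 60.0 | 50.1 | 49.7 |
| green | 80.0 | 50.7 | 50.1 |
| green | 120 | 51.1 | 49.3 |

(readings scatter by 0.5 percentage points)

1. share of other capture product in other capture product plus target at 1.0 min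
2. share of other capture product in other capture product plus target at 12 min
3. share of other capture product in other capture product plus target at 2.5 h

- solid substrate is a solid; its amount is given per volume of the solution
- the numbers in the tables scatter with a standard deviation of 0.5 percentage points
- steps under discussion: starting material -> intermediate; first nucleophile + intermediate -> target; second nucleophile + intermediate -> other capture product; starting material -> decomposition product; solid substrate <-> starting material
- at the start none of the solid substrate is in solution

The last violet reading holds 99.9 % of the charge in the two products, so I count that charge as captured, and the nucleophiles left then give S = 4.93, the selectivity factor.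

My first extreme for the flask has both nucleophiles standing at their charges, which puts the share of other capture product at 25.8 %. My second has the whole charge captured: if 40.0 % of it were other capture product, S would make the two consumptions add up to 100.5 % of the charge, which is more than the charge, so my reckoning puts the end share just under 40.0 %.

The real flask travels from the first extreme to the second as capture proceeds. The green run has captured 0.671 M at 10.0 min, a feed of 0.0671 M min⁻¹. If the flask keeps that feed, it has captured 0.0671 M at 1.0 min, close to the first extreme, and 0.805 M at 12 min, past the middle. So the share to watch is the one that climbs while the solid goes in.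

The forecast gives 25.9 %, 35.7 % and 39.5 %, taking “a solubility-limited zero-order feed of about 0.067 M/min”.

The flask gives 25.5 %, 35.7 % and 39.3 %, each within the tolerance.

    starting material → intermediate (k = 0.0147 s⁻¹)
    first nucleophile + intermediate → target (k = 3.62 M⁻¹ s⁻¹)
    second nucleophile + intermediate → other capture product (k = 0.713 M⁻¹ s⁻¹)
    starting material → decomposition product (k = 6.20 × 10⁻⁷ s⁻¹)
    solid substrate ⇌ starting material, rate k5*(cs5 - [starting material]) while solid is left; crystals form when [starting material] > cs5 (solubility = 0.930 M, k = 0.00150 s⁻¹)

At 2.50 h the flask has 67 % of its second nucleophile left, which S turns into 14.1 % of the first, against 13 % in the flask. The forecast's end share stands for this charge of second nucleophile: the neighbour flask with 2.0 M of it keeps 76 %, S makes that 26.2 % of the first against 25 % in that neighbour, and its share ends at 47.6 %.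

Readings and results were computed for an exercise, and the scatter is random.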